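## Structural features

The target 10 is a 2,3-dihydro-1-benzofuran: a benzene ring A (C3a, C4, C5, C6, C7, C7a) fused along C3a–C7a to the oxygen heterocycle ring B (O1, C2, C3, C3a, C7a). C2 carries a 3,4,5-trimethoxyphenyl ring and C3 a hydroxymethyl group (C9); these two adjacent stereocentres are trans and have the 2R,3S configuration. C5, para to the ring oxygen on C7a, carries an (E)-3-hydroxyprop-1-enyl chain. The fragile parts are the C2–O1 bond, a benzylic ether next to an electron-rich arene that is prone to acid-induced ionisation and to hydrogenolysis, and the cinnamyl-type allylic alcohol, which tolerates neither acid, nor oxidants, nor alkene-reducing conditions. The carbon count is small; the real difficulty is to set the two contiguous stereocentres of ring B in the relative and the absolute sense while ring B is joined to ring A through two adjacent carbons. The key step exploits exactly this: C7a and C3a are the ipso/ortho pair of an aryl iodide whose para position is C5, and O1–C2–C3 with C9 and the aryl group is the oxygen and the two carbons of a 2,3-disubstituted oxirane. Because one oxirane C–O bond is kept (O1–C2) and the other is replaced with inversion (C3–C3a), the trans relation of 10 corresponds to a cis-oxirane, that is, to a Z-alkene and one asymmetric epoxidation.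

## Logic of the disconnections

10 ⇒ 9. Only the O–Si bond on the C9 oxygen is cut. The C9 hydroxyl has to be masked through the key step, since a free alkoxide next to the oxirane would shift the ring (Payne rearrangement) and would compete for the C–O closure. The demand on the forward step is a neutral unmasking, which fluoride meets.

9 ⇒ 8. No skeletal bond is cut; the allylic CH2OH of the C5 chain is traced back to an ester carbonyl. The three chain carbons are then present from the start, and the acceptor conjugated to C7a is what the key step wants electronically. The forward step must reduce the ester by 1,2-addition and spare the silyl ether and the C2–O1 bond.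

8 ⇒ 7 + 5. The bonds C3–C3a and O1–C7a are cut, ring B is opened, and the molecule falls into two pieces of similar size. 7 supplies ring A with its chain; 5 supplies O1, C2, C3, C9 and the trimethoxyphenyl ring with all stereochemical information. The demands are heavy.
- The carbon attacked must be oxirane C2 of 5 (the one bearing C9, which becomes C3 of 8). The benzylic oxirane C3 keeps its oxygen and becomes C2 of 8.
- The attack must go with inversion, so 5 has to be the cis-(2R,3S) isomer. The 2R,3S descriptors of 5 and of 8 coincide only because the CIP priorities change at both centres.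
- 7 has two free ortho positions and must be alkylated once only. This is answered by a bridgehead-substituted norbornene and an excess of 7, not by a blocking group on 7, which would cost two steps and a removal that 10 would not tolerate.

7 ⇒ 6. The chain C=C bond is cut, which leads to a commercial aldehyde and a two-carbon ylide. The forward step has to be E-selective.

5 ⇒ 4. The O–Si bond is cut. A tert-butyldimethylsilyl ether is chosen because it withdraws the least electron density from oxirane C2, is small enough not to screen that carbon, and leaves with fluoride.

4 ⇒ 3. Both C–O bonds of the oxirane are cut. An allylic alcohol allows reagent-controlled asymmetric epoxidation, and the cis relation is stored as Z geometry. The forward step must use the D-(−)-tartrate to make oxirane C2 R, and 3 must be geometrically pure, since any E-isomer would end up as the cis diastereomer of 8.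

3 ⇒ 2. No skeletal bond is cut; the allylic alcohol is traced back to an ester. The gain is that Z/E purity can be secured by purification at the ester stage. The forward reduction must not isomerise the alkene.

2 ⇒ 1. The C=C bond is cut, which leads to a cheap commercial aldehyde. A kinetically Z-selective olefination is preferred to an alkyne semi-hydrogenation because it has no over-reduction problem. The demand is high Z selectivity.

## Other disconnections considered

Alternative 1: The cut falls on C3–C9 and on the C2–aryl bond, with ring B taken from an aromatic benzofuran.
- Forward key step: a boron ate complex carrying the benzofuran-2-yl and the trimethoxyphenyl group is attacked at C3 by a chiral allylpalladium electrophile (Pd2(dba)3, chiral bisphosphine, an allyl ester). The aryl group shifts from boron to C2 on the face opposite the incoming allyl group. The product is A1, (2R,3R)-3-allyl-5-bromo-2-(pinacolboryl)-2-(3,4,5-trimethoxyphenyl)-2,3-dihydrobenzofuran.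
- In favour: both stereocentres would come from one catalyst-controlled step on flat, achiral partners, the trans relation is inherent in the mechanism, and the bromine at C5 is a ready handle.
- Against: A1 is not at the constitution of 10. Boron on C2 must be replaced by hydrogen with retention at a tertiary, benzylic, oxygen-bearing carbon. The allyl group holds three carbons where one is wanted, so isomerisation, oxidative cleavage next to an electron-rich arene and reduction are needed before the C5 chain can be attached.
- Comparison: on structure the chosen key step is ahead, because 8 has every carbon of 10 at or next to its final oxidation level. On mechanism Alternative 1 is the better: its selectivities rest on ligand control in a documented reaction class, whereas the chosen plan rests on an untested regiochemical preference. On step economy the two are about equal, since Alternative 1 spends after the key step what it saves before it.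

Alternative 2: Three bonds of ring A are cut (C3a–C7a, C4–C5, C6–C7), so that rings A and B close in the same event.
- Forward key step: Cp*RuCl(cod) would join, in a (2+2+2) cyclotrimerisation, a silyl-capped ynol ether and an ethynyl group that hang on the stereodefined O1–C2–C3 unit with the terminal alkyne of an external enyne. The product is A2, the (2R,3S)-trans-7-triisopropylsilyl dihydrobenzofuran with both hydroxyl groups as tert-butyldimethylsilyl ethers.
- In favour: the metal never touches C2 or C3, so the key step carries no stereochemical risk. Cyclotrimerisation of tethered diynes with alkynes is a well-documented benzene synthesis, and the bulky silyl group should steer the external substituent to C5.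
- Against: the stereochemical problem is only moved into the acyclic tether. The most direct way to it opens the same kind of oxirane at the same non-benzylic carbon, so the regiochemical question of the chosen plan returns. The ynol ether must be built on a secondary benzylic alcohol in several sensitive steps, the enyne must react through its alkyne only, and the silicon on C7 of A2 must be removed with acid or forcing fluoride next to a benzylic ether.
- Comparison: on the reliability of the key step and on stereochemical safety within it, Alternative 2 is the better. On structure it is weaker, because A2 needs a harsher end-game than 8. On step economy the chosen plan is clearly ahead.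

Alternative 3: The cut falls on O1–C2 and C3–C9 of an aromatic benzofuran, with the stereocentres added afterwards.
- Forward key step: PdI2 with KI under CO and air in methanol would add the phenol oxygen to the alkyne of an ortho-alkynylphenol and carbonylate the resulting C3–palladium bond. The product is A3, methyl 5-bromo-2-(3,4,5-trimethoxyphenyl)benzofuran-3-carboxylate.
- In favour: the heterocyclisation–alkoxycarbonylation is robust and cheap, A3 holds the complete carbon skeleton with C9 as an ester and a bromine for the C5 chain, and both esters could be reduced in one final operation.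
- Against: every stereochemical decision is postponed to the reduction of a tetrasubstituted, aromatic, donor–acceptor C2=C3 bond. Hydrogenation would add cis, so C3 would then have to be epimerised, and dissolving-metal reduction would give the trans isomer only as a racemate. A highly enantioselective reduction of a benzofuran of this substitution type cannot be assumed.
- Comparison: on skeletal construction Alternative 3 is the better, and on step count it is equal or slightly shorter. On stereochemistry the chosen plan is ahead in principle, because both centres derive stereospecifically from an enantiopure oxirane. Both plans contain one stereo-defining step without direct precedent.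

Key step: step 6

Assumption: the bridgehead-substituted norbornene of step 6 (1-methylbicyclo[2.2.1]hept-2-ene) is a substoichiometric mediator obtained separately; it transfers no atoms to 8 and is not counted as a step.

## Route

Step 1
Reactants: 1 3,4,5-trimethoxybenzaldehyde
Product: 2 methyl (Z)-3-(3,4,5-trimethoxyphenyl)prop-2-enoate
Conditions: (CF3CH2O)2P(O)CH2CO2Me, KN(SiMe3)2, 18-crown-6, THF, −78 °C
Reagents that add atoms: methyl 2-[bis(2,2,2-trifluoroethoxy)phosphoryl]acetate, COC(=O)CP(=O)(OCC(F)(F)F)OCC(F)(F)F
Why: Still–Gennari variant of the Horner–Wadsworth–Emmons olefination; with the electron-poor phosphonate and a dissociated potassium enolate the first-formed adduct should collapse faster than it equilibrates, so the Z-enoate is expected as the main isomer, and residual E-isomer can be removed here by chromatography.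

Step 2
Reactants: 2 methyl (Z)-3-(3,4,5-trimethoxyphenyl)prop-2-enoate
Product: 3 (Z)-3-(3,4,5-trimethoxyphenyl)prop-2-en-1-ol
Conditions: iBu2AlH (2.2 equiv), CH2Cl2, −78 °C; aq. potassium sodium tartrate
Reagents that add atoms: none
Why: 1,2-Reduction of an α,β-unsaturated ester with iBu2AlH is standard and should leave the Z geometry and the aryl methyl ethers untouched at low temperature.

Step 3
Reactants: 3 (Z)-3-(3,4,5-trimethoxyphenyl)prop-2-en-1-ol
Product: 4 [(2R,3S)-3-(3,4,5-trimethoxyphenyl)oxiran-2-yl]methanol (cis-oxirane)
Conditions: Ti(OiPr)4 (10 mol %), D-(−)-diisopropyl tartrate (12 mol %), tBuOOH (2 equiv), 4 Å molecular sieves, CH2Cl2, −20 °C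
Reagents that add atoms: tert-butyl hydroperoxide, CC(C)(C)OO
Why: Katsuki–Sharpless asymmetric epoxidation; the allylic hydroxyl binds the titanium tartrate complex, which delivers the peroxide oxygen to one alkene face, and the D-(−)-tartrate should make oxirane C2 R. The syn-specific oxygen transfer to the Z-alkene fixes the cis relation and hence C3 as S.

Step 4
Reactants: 4 [(2R,3S)-3-(3,4,5-trimethoxyphenyl)oxiran-2-yl]methanol
Product: 5 tert-butyl(dimethyl){[(2R,3S)-3-(3,4,5-trimethoxyphenyl)oxiran-2-yl]methoxy}silane (cis-oxirane)
Conditions: TBSCl, imidazole, CH2Cl2, 0 °C to rt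
Reagents that add atoms: tert-butyl(chloro)dimethylsilane, CC(C)(C)[Si](C)(C)Cl
Why: Silylation of a primary alcohol under mildly basic, non-nucleophilic conditions, which should leave the oxirane and both stereocentres untouched.

Step 5
Reactants: 6 4-iodobenzaldehyde
Product: 7 ethyl (E)-3-(4-iodophenyl)prop-2-enoate
Conditions: Ph3P=CHCO2Et, toluene, 80 °C
Reagents that add atoms: ethyl (triphenylphosphoranylidene)acetate, CCOC(=O)C=P(c1ccccc1)(c1ccccc1)c1ccccc1
Why: Wittig olefination with a stabilised ylide, which is expected to give the E-cinnamate; the aryl iodide is inert under these conditions.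

Step 6
Reactants: 7 ethyl (E)-3-(4-iodophenyl)prop-2-enoate (1.5 equiv); 5 tert-butyl(dimethyl){[(2R,3S)-3-(3,4,5-trimethoxyphenyl)oxiran-2-yl]methoxy}silane (1.0 equiv)
Product: 8 ethyl (E)-3-[(2R,3S)-3-({[tert-butyl(dimethyl)silyl]oxy}methyl)-2-(3,4,5-trimethoxyphenyl)-2,3-dihydro-1-benzofuran-5-yl]prop-2-enoate (2,3-trans)
Conditions: Pd(OAc)2 (10 mol %), XPhos (20 mol %), 1-methylbicyclo[2.2.1]hept-2-ene (50 mol %), K2CO3 (2.5 equiv), 1,4-dioxane, 90 °C, argon
Reagents that add atoms: none
Why: Proposed new method: the closest known reaction type is the palladium/norbornene (Catellani-type) annulation of ortho-substituted aryl iodides with terminal epoxides to 2,3-dihydrobenzofurans, and its extension to an ortho-unsubstituted iodide and to a cis-2,3-disubstituted oxirane that must open at its non-benzylic carbon is not established. Mechanistically, zerovalent palladium should insert into the C–I bond of 7, the norbornene should insert into the aryl–palladium bond, and carbonate-assisted ortho C–H palladation should give the five-membered aryl–norbornyl palladacycle of divalent palladium. This electron-rich palladacycle is expected to attack oxirane C2 of 5 (the carbon bearing CH2OSi) from the side opposite its C–O bond, giving a tetravalent palladium alkyl alkoxide whose aryl–alkyl reductive elimination forms C3–C3a. β-Carbon elimination then expels the norbornene, and the resulting arylpalladium alkoxide of divalent palladium closes ring B by C(aryl)–O reductive elimination at the ipso carbon (O1–C7a) from a six-membered oxapalladacycle, a metal-templated closure in which no free nucleophile attacks carbon. C2 keeps the configuration of oxirane C3 because its C–O bond is never broken, and the new stereocentre C3 is set by the stereospecific inversion at oxirane C2, so that the cis-oxirane should map onto the trans-2R,3S product under substrate control alone. The step needs regioselectivity for the silyloxymethyl-bearing carbon over the benzylic one; what the substrate offers is the lower steric demand of CH2OSi compared with an aryl ring for a bulky metal nucleophile, a silyl ether that is the least electron-withdrawing protection of the neighbouring oxygen, a trimethoxyphenyl ring whose twisted 4-methoxy group stabilises benzylic cation character only moderately, and Lewis-acid-free carbonate conditions. It also needs a single ortho alkylation of an iodide with two free ortho positions, which the bridgehead-substituted norbornene (faster extrusion after the first alkylation) and the excess of 7 over 5 are meant to secure. The para acrylate makes the ipso carbon electron-poor, which should favour C–O reductive elimination over β-hydride loss from the alkoxide, and as a 1,2-disubstituted alkene it is a far poorer Heck acceptor than the norbornene, so it should remain a spectator.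

Step 7
Reactants: 8 ethyl (E)-3-[(2R,3S)-3-({[tert-butyl(dimethyl)silyl]oxy}methyl)-2-(3,4,5-trimethoxyphenyl)-2,3-dihydro-1-benzofuran-5-yl]prop-2-enoate
Product: 9 (E)-3-[(2R,3S)-3-({[tert-butyl(dimethyl)silyl]oxy}methyl)-2-(3,4,5-trimethoxyphenyl)-2,3-dihydro-1-benzofuran-5-yl]prop-2-en-1-ol
Conditions: iBu2AlH (2.5 equiv), CH2Cl2, −78 °C; aq. potassium sodium tartrate
Reagents that add atoms: none
Why: iBu2AlH reduces the conjugated ethyl ester to the allylic alcohol by 1,2-hydride delivery; the silyl ether, the C2–O1 bond and the E-alkene should not react at −78 °C, and neither stereocentre is touched.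

Step 8
Reactants: 9 (E)-3-[(2R,3S)-3-({[tert-butyl(dimethyl)silyl]oxy}methyl)-2-(3,4,5-trimethoxyphenyl)-2,3-dihydro-1-benzofuran-5-yl]prop-2-en-1-ol
Product: 10 (E)-3-[(2R,3S)-3-(hydroxymethyl)-2-(3,4,5-trimethoxyphenyl)-2,3-dihydro-1-benzofuran-5-yl]prop-2-en-1-ol (target)
Conditions: Bu4NF, THF, 0 °C to rt
Reagents that add atoms: none
Why: Fluoride-induced cleavage of the Si–O bond (desilylation) under essentially neutral conditions, which should spare the allylic alcohol and the benzylic ether and leave both stereocentres as set in step 6.

## Compound list

1 | 3,4,5-trimethoxybenzaldehyde | COc1cc(C=O)cc(OC)c1OC | starting material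
2 | methyl (Z)-3-(3,4,5-trimethoxyphenyl)prop-2-enoate | COC(=O)/C=C\c1cc(OC)c(OC)c(OC)c1 | intermediate
3 | (Z)-3-(3,4,5-trimethoxyphenyl)prop-2-en-1-ol | OC/C=C\c1cc(OC)c(OC)c(OC)c1 | intermediate
4 | [(2R,3S)-3-(3,4,5-trimethoxyphenyl)oxiran-2-yl]methanol (cis) | COc1cc([C@@H]2O[C@@H]2CO)cc(OC)c1OC | intermediate
5 | tert-butyl(dimethyl){[(2R,3S)-3-(3,4,5-trimethoxyphenyl)oxiran-2-yl]methoxy}silane (cis) | COc1cc([C@@H]2O[C@@H]2CO[Si](C)(C)C(C)(C)C)cc(OC)c1OC | intermediate
6 | 4-iodobenzaldehyde | O=Cc1ccc(I)cc1 | starting material
7 | ethyl (E)-3-(4-iodophenyl)prop-2-enoate | CCOC(=O)/C=C/c1ccc(I)cc1 | intermediate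
8 | ethyl (E)-3-[(2R,3S)-3-({[tert-butyl(dimethyl)silyl]oxy}methyl)-2-(3,4,5-trimethoxyphenyl)-2,3-dihydro-1-benzofuran-5-yl]prop-2-enoate (trans) | COc1cc([C@@H]2Oc3ccc(/C=C/C(=O)OCC)cc3[C@H]2CO[Si](C)(C)C(C)(C)C)cc(OC)c1OC | intermediate
9 | (E)-3-[(2R,3S)-3-({[tert-butyl(dimethyl)silyl]oxy}methyl)-2-(3,4,5-trimethoxyphenyl)-2,3-dihydro-1-benzofuran-5-yl]prop-2-en-1-ol (trans) | COc1cc([C@@H]2Oc3ccc(/C=C/CO)cc3[C@H]2CO[Si](C)(C)C(C)(C)C)cc(OC)c1OC | intermediate
10 | (E)-3-[(2R,3S)-3-(hydroxymethyl)-2-(3,4,5-trimethoxyphenyl)-2,3-dihydro-1-benzofuran-5-yl]prop-2-en-1-ol (trans) | COc1cc([C@@H]2Oc3ccc(/C=C/CO)cc3[C@H]2CO)cc(OC)c1OC | target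

## Step count and least certain steps

Total steps: 8. Longest linear sequence: 7 (steps 1–4, 6, 7, 8); step 5 is the second branch.

Step 6 (key step, new method). The processes most likely to spoil it are:
- opening at the benzylic oxirane carbon, which would lead to the regioisomeric ring or, through benzylic C–O insertion of zerovalent palladium and hydride shift, to isomerisation of the oxirane to a ketone;
- loss of stereospecificity if iodide opens the oxirane first and the palladacycle then displaces iodide (double inversion, cis product);
- a second ortho alkylation or retention of norbornene, because 7 has no ortho substituent;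
- slow reaction of the hindered internal oxirane, so that the palladacycle decays;
- migration of the silyl group to the secondary alkoxide followed by closure through the wrong oxygen.

The fallback uses known chemistry only, sets out from 1 and comes back at 8. 2-(5-Bromo-2-fluorophenyl)acetic acid is coupled with (R)-4-benzyloxazolidin-2-one (pivaloyl chloride, Et3N, LiCl, THF) to give (R)-4-benzyl-3-[2-(5-bromo-2-fluorophenyl)acetyl]oxazolidin-2-one F1. Its dibutylboron Z-enolate (Bu2BOTf, iPr2NEt, CH2Cl2, −78 °C) should add to 1 in an Evans syn-aldol reaction to give (R)-4-benzyl-3-[(2R,3R)-2-(5-bromo-2-fluorophenyl)-3-hydroxy-3-(3,4,5-trimethoxyphenyl)propanoyl]oxazolidin-2-one F2, which sets both stereocentres under auxiliary control. LiBH4 (THF, MeOH, 0 °C) removes the auxiliary reductively to give (1R,2S)-2-(5-bromo-2-fluorophenyl)-1-(3,4,5-trimethoxyphenyl)propane-1,3-diol F3. Selective silylation of the primary hydroxyl (TBSCl, imidazole, CH2Cl2, 0 °C) gives (1R,2S)-2-(5-bromo-2-fluorophenyl)-3-{[tert-butyl(dimethyl)silyl]oxy}-1-(3,4,5-trimethoxyphenyl)propan-1-ol F4. A Mizoroki–Heck reaction with ethyl acrylate (Pd(OAc)2, P(o-tol)3, Et3N, DMF, 100 °C) gives ethyl (E)-3-{3-[(1R,2S)-3-{[tert-butyl(dimethyl)silyl]oxy}-1-hydroxy-1-(3,4,5-trimethoxyphenyl)propan-2-yl]-4-fluorophenyl}prop-2-enoate F5, in which the fluorine is para to an acceptor. Deprotonation of the secondary alcohol (KN(SiMe3)2, THF, 0 °C to rt) should then close ring B by intramolecular nucleophilic aromatic substitution of fluoride, with retention at both centres, so that the syn-aldol relation becomes the trans ring relation of 8.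

Step 3. Z-Allylic alcohols are the slowest and least selective substrate class of this epoxidation, so the enantiomeric purity of 4 may be insufficient. In addition the benzylic oxirane may be opened by isopropoxide or hydroperoxide on titanium during the long reaction. The fallback sets out from 2 and comes back at 4. Jacobsen epoxidation of 2 with the (S,S) enantiomer of [N,N'-bis(3,5-di-tert-butylsalicylidene)cyclohexane-1,2-diaminato]manganese chloride (aq. NaOCl, 4-phenylpyridine N-oxide, CH2Cl2, 0 °C) should give methyl (2S,3S)-3-(3,4,5-trimethoxyphenyl)oxirane-2-carboxylate F6, the cis-glycidic ester with the same spatial arrangement as 4. Reduction of the ester with NaBH4 (MeOH, 0 °C) gives 4.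

Step 1. The risk is erosion of the kinetic Z selectivity; E-isomer that escapes purification would be carried into a trans-oxirane and finally into the cis diastereomer of 8. The fallback sets out from 1 and comes back at 3, bypassing 2. Ohira–Bestmann homologation of 1 (dimethyl (1-diazo-2-oxopropyl)phosphonate, K2CO3, MeOH, rt) gives 5-ethynyl-1,2,3-trimethoxybenzene F7. Deprotonation (nBuLi, THF, −78 °C) and addition to paraformaldehyde gives 3-(3,4,5-trimethoxyphenyl)prop-2-yn-1-ol F8. Syn semi-hydrogenation (H2, Pd/CaCO3 poisoned with Pb(OAc)2, quinoline, EtOAc, rt) gives 3.

## Further compounds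

F1 | step 6 | (R)-4-benzyl-3-[2-(5-bromo-2-fluorophenyl)acetyl]oxazolidin-2-one | O=C(Cc1cc(Br)ccc1F)N1[C@H](Cc2ccccc2)COC1=O
F2 | step 6 | (R)-4-benzyl-3-[(2R,3R)-2-(5-bromo-2-fluorophenyl)-3-hydroxy-3-(3,4,5-trimethoxyphenyl)propanoyl]oxazolidin-2-one | O=C([C@H](c1cc(Br)ccc1F)[C@@H](O)c1cc(OC)c(OC)c(OC)c1)N1[C@H](Cc2ccccc2)COC1=O
F3 | step 6 | (1R,2S)-2-(5-bromo-2-fluorophenyl)-1-(3,4,5-trimethoxyphenyl)propane-1,3-diol | OC[C@H](c1cc(Br)ccc1F)[C@@H](O)c1cc(OC)c(OC)c(OC)c1
F4 | step 6 | (1R,2S)-2-(5-bromo-2-fluorophenyl)-3-{[tert-butyl(dimethyl)silyl]oxy}-1-(3,4,5-trimethoxyphenyl)propan-1-ol | CC(C)(C)[Si](C)(C)OC[C@H](c1cc(Br)ccc1F)[C@@H](O)c1cc(OC)c(OC)c(OC)c1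
F5 | step 6 | ethyl (E)-3-{3-[(1R,2S)-3-{[tert-butyl(dimethyl)silyl]oxy}-1-hydroxy-1-(3,4,5-trimethoxyphenyl)propan-2-yl]-4-fluorophenyl}prop-2-enoate | CCOC(=O)/C=C/c1ccc(F)c(c1)[C@@H](CO[Si](C)(C)C(C)(C)C)[C@@H](O)c1cc(OC)c(OC)c(OC)c1
F6 | step 3 | methyl (2S,3S)-3-(3,4,5-trimethoxyphenyl)oxirane-2-carboxylate (cis) | COc1cc([C@@H]2O[C@@H]2C(=O)OC)cc(OC)c1OC
F7 | step 1 | 5-ethynyl-1,2,3-trimethoxybenzene | C#Cc1cc(OC)c(OC)c(OC)c1
F8 | step 1 | 3-(3,4,5-trimethoxyphenyl)prop-2-yn-1-ol | OCC#Cc1cc(OC)c(OC)c(OC)c1
A1 | alternative 1 | (2R,3R)-5-bromo-3-(prop-2-en-1-yl)-2-(4,4,5,5-tetramethyl-1,3,2-dioxaborolan-2-yl)-2-(3,4,5-trimethoxyphenyl)-2,3-dihydro-1-benzofuran (aryl and allyl trans) | COc1cc([C@]2(B3OC(C)(C)C(C)(C)O3)Oc3ccc(Br)cc3[C@H]2CC=C)cc(OC)c1OC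
A2 | alternative 2 | (2R,3S)-trans-5-[(E)-3-{[tert-butyl(dimethyl)silyl]oxy}prop-1-enyl]-3-({[tert-butyl(dimethyl)silyl]oxy}methyl)-7-[tri(propan-2-yl)silyl]-2-(3,4,5-trimethoxyphenyl)-2,3-dihydro-1-benzofuran | COc1cc([C@@H]2Oc3c([Si](C(C)C)(C(C)C)C(C)C)cc(/C=C/CO[Si](C)(C)C(C)(C)C)cc3[C@H]2CO[Si](C)(C)C(C)(C)C)cc(OC)c1OC
A3 | alternative 3 | methyl 5-bromo-2-(3,4,5-trimethoxyphenyl)-1-benzofuran-3-carboxylate | COC(=O)c1c(-c2cc(OC)c(OC)c(OC)c2)oc2ccc(Br)cc12
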